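## Retrosyn­thetic overview

1. 34 ⇐ 33 ⇐ 31 by reductive allylic transposition (C13′ carbonate → H‑7′ and C11′=C13′). The last ring to close is the seven-membered ring C1′–C10′–C9′–C8′–C7′–C6′–C5′ of the primed half, cut at C5′–C6′.
2. Enabling feature: C5′ is the β-carbon of the C3′ ketone whose α-carbon C4′ carries the exocyclic C15′ methylene, and C6′ is the γ-carbon of the lactone. C5′–C6′ is thus the retron of a vinylogous Michael addition–β-elimination between a Morita–Baylis–Hillman acetate (29) and a furanone dienolate, which also unveils C4′=C15′.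
3. 29 ⇐ Diels–Alder adduct 26: the cyclohexene C2′–C1′=C10′–C14′–C15–C4 comes from 1-siloxy diene 25 and the exocyclic enone of 20 (7-epi-dehydrozaluzanin C). The 5′-silyloxy group of 25 is a temporary handle that masks the C4′=C5′ enone until step 17.
4. 20 is made by the same closure on monomer 15, which rehearses the key step. 15 and 25 both come from one silyl enol ether 11 = (R)-4-silyloxycyclopentenone 10 + butenolide vinyl bromide 9.
5. Ring order: furanone (step 1) → seven-membered ring of the unprimed half (step 9) → cyclohexene (step 16) → seven-membered ring of the primed half (step 20); both cyclopentane rings come from 10.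

Key step: step 20

Remark (stereochemistry): in the given structure both γ-lactones are cis-fused (H‑6/H‑7 and H‑6′/H‑7′ cis, H‑5/H‑6 trans), so neither half is taken from natural trans-fused guaianolides and both are built de novo.

Remark (conventions): guaianolide numbering is used. The unprimed half contains spiro carbon C4; the primed half contains the carbinol C2′. α face of the unprimed cyclopentane = face of H‑1/H‑5; α face of the primed cyclopentane = face of the 2′-oxygen. R = 4-(4-{[(tert-butyldiphenylsilyl)oxy]methyl}-5-oxo-2,5-dihydrofuran-3-yl)but-1-en-2-yl. TBS = tert-butyldimethylsilyl, TBDPS = tert-butyldiphenylsilyl, TES = triethylsilyl.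

## Route

Step 1
Reactants: 1 but-2-yne-1,4-diol; 2 (4-bromobut-1-yn-1-yl)trimethylsilane
Product: 5 3-(hydroxymethyl)-4-[4-(trimethylsilyl)but-3-yn-1-yl]furan-2(5H)-one, via Grignard reagent 3 (not isolated), via alkenylmagnesium chelate 4 (not isolated)
Conditions: 2, Mg, THF, rt; 1, EtMgBr (2 equiv), THF, 0 °C; then 3 (1.3 equiv), CuI (10 mol%), 65 °C; CO2, −20 °C to rt; 2 M HCl
Reagents that add atoms: carbon dioxide (O=C=O)
Why: Copper-catalysed anti-carbomagnesiation of the bis(bromomagnesium) alkoxide of 1 places the alkyl group and magnesium trans on the alkene (chelate 4), and carboxylation followed by acidification lactonises the cis γ-hydroxy acid to the 3,4-disubstituted butenolide; no stereocentre is formed.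

Step 2
Reactants: 5 3-(hydroxymethyl)-4-[4-(trimethylsilyl)but-3-yn-1-yl]furan-2(5H)-one
Product: 6 4-(but-3-yn-1-yl)-3-(hydroxymethyl)furan-2(5H)-one
Conditions: TBAF (1.1 equiv), AcOH (1.2 equiv), THF, 0 °C
Reagents that add atoms: none
Why: Buffered fluoride removes the alkynyl trimethylsilyl group (protodesilylation) without opening the lactone.

Step 3
Reactants: 6 4-(but-3-yn-1-yl)-3-(hydroxymethyl)furan-2(5H)-one
Product: 7 4-(but-3-yn-1-yl)-3-{[(tert-butyldiphenylsilyl)oxy]methyl}furan-2(5H)-one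
Conditions: TBDPSCl, imidazole, DMF, rt
Reagents that add atoms: tert-butyl(chloro)diphenylsilane (CC(C)(C)[Si](Cl)(c1ccccc1)c1ccccc1)
Why: Standard silylation of the primary alcohol; the acid-stable silyl ether is a poor leaving group, so it should survive the later dienolate chemistry and the acidic eliminations.

Step 4
Reactants: 7 4-(but-3-yn-1-yl)-3-{[(tert-butyldiphenylsilyl)oxy]methyl}furan-2(5H)-one
Product: 9 4-(3-bromobut-3-en-1-yl)-3-{[(tert-butyldiphenylsilyl)oxy]methyl}furan-2(5H)-one, via bromoalkenylborane 8 (not isolated)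
Conditions: B-bromo-9-BBN (1.1 equiv), CH2Cl2, −78 to 0 °C; then AcOH, 0 °C
Reagents that add atoms: B-bromo-9-borabicyclo[3.3.1]nonane (BrB1C2CCCC1CCC2)
Why: Syn-bromoboration of the terminal alkyne puts boron on the terminal and bromine on the internal carbon, and protodeboronation with acetic acid gives the 2-bromo-1-alkene (net Markovnikov hydrobromination).

Step 5
Reactants: 9 4-(3-bromobut-3-en-1-yl)-3-{[(tert-butyldiphenylsilyl)oxy]methyl}furan-2(5H)-one; 10 (R)-4-[(tert-butyldimethylsilyl)oxy]cyclopent-2-en-1-one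
Product: 11 trans-4-(TBS-oxy)-3-R-1-(TES-oxy)cyclopent-1-ene
Conditions: NiCl2(dme) (10 mol%), neocuproine (12 mol%), Mn powder (2 equiv), Et3SiCl (1.5 equiv), DMF, rt
Reagents that add atoms: chlorotriethylsilane (CC[Si](Cl)(CC)CC)
Why: Nickel-catalysed reductive conjugate addition of an alkenyl bromide to an enone with chlorosilane trapping: the alkenyl group should add to the β-carbon anti to the silyloxy stereocentre of 10, which sets C1 trans to OTBS, and the enolate is fixed regiospecifically as the triethylsilyl enol ether.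

Step 6
Reactants: 11 trans-4-(TBS-oxy)-3-R-1-(TES-oxy)cyclopent-1-ene
Product: 13 (R)-4-R-cyclopent-2-en-1-one, via silyloxy ketone 12 (not isolated)
Conditions: AcOH/H2O 9:1, 60 °C
Reagents that add atoms: none
Why: Acidic hydrolysis of the silyl enol ether gives the β-silyloxy ketone 12, which should lose tert-butyldimethylsilanol by acid-catalysed β-elimination (the dehydration known for β-oxygenated cyclopentanones) without touching C1 or, since no base is present, the acidic butenolide.

Step 7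
Reactants: 13 (R)-4-R-cyclopent-2-en-1-one
Product: 14 2-(hydroxymethyl)-4-R-cyclopent-2-en-1-one
Conditions: 37% aq. CH2O (3 equiv), DMAP (0.3 equiv), THF/H2O 1:1, rt
Reagents that add atoms: formaldehyde (C=O)
Why: Morita–Baylis–Hillman reaction of the cyclopentenone with formaldehyde under nucleophilic catalysis installs C15 at C4.

Step 8
Reactants: 14 2-(hydroxymethyl)-4-R-cyclopent-2-en-1-one
Product: 15 (5-oxo-3-R-cyclopent-1-en-1-yl)methyl acetate
Conditions: Ac2O, pyridine, DMAP (cat.), CH2Cl2, 0 °C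
Reagents that add atoms: acetic anhydride (CC(=O)OC(C)=O)
Why: Acetylation turns the allylic alcohol into the leaving group for the addition–elimination.

Step 9
Reactants: 15 (5-oxo-3-R-cyclopent-1-en-1-yl)methyl acetate
Product: 17 13-(TBDPS-oxy)-3-oxoguaia-4(15),7(11),10(14)-trien-12,6-olide (1α-H, 5α-H, 6β-H), via caesium enolate 16 (not isolated)
Conditions: Cs2CO3 (1.5 equiv), MeCN (0.005 M), 0 °C to rt
Reagents that add atoms: none
Why: Intramolecular vinylogous Michael addition–β-elimination (SN2′ alkylation of a Morita–Baylis–Hillman acetate by a furanone dienolate, 7-(enolendo)-exo-trig): the tether delivers C6 to C5 on the face of the C1 side chain (cis ring fusion), an open antiperiplanar transition state with the small C6–H between C1 and C4 should set H‑6 anti to H‑5, and loss of acetate from enolate 16 gives the exocyclic enone.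

Step 10
Reactants: 17 13-(TBDPS-oxy)-3-oxoguaia-4(15),7(11),10(14)-trien-12,6-olide
Product: 18 13-hydroxy-3-oxoguaia-4(15),7(11),10(14)-trien-12,6-olide
Conditions: HF·pyridine, THF, 0 °C to rt
Reagents that add atoms: none
Why: Fluoride-mediated cleavage of the silyl ether under non-basic conditions.

Step 11
Reactants: 18 13-hydroxy-3-oxoguaia-4(15),7(11),10(14)-trien-12,6-olide
Product: 19 13-[(methoxycarbonyl)oxy]-3-oxoguaia-4(15),7(11),10(14)-trien-12,6-olide
Conditions: ClCO2Me, pyridine, CH2Cl2, 0 °C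
Reagents that add atoms: methyl chloroformate (COC(=O)Cl)
Why: Carbonate formation gives the allylic leaving group needed for ionisation by zerovalent palladium.

Step 12
Reactants: 19 13-[(methoxycarbonyl)oxy]-3-oxoguaia-4(15),7(11),10(14)-trien-12,6-olide
Product: 20 7-epi-dehydrozaluzanin C [3-oxoguaia-4(15),10(14),11(13)-trien-12,6-olide, 1α-H, 5α-H, 6β-H, 7β-H]
Conditions: Pd2(dba)3·CHCl3 (2.5 mol%), PBu3 (10 mol%), HCO2H, Et3N, THF, rt
Reagents that add atoms: none
Why: Palladium-catalysed formate reduction of the allylic carbonate (Tsuji–Trost-type hydrogenolysis) with allylic transposition: the 2-acyl-π-allylpalladium should form on the convex face syn to H‑6 and transfer hydride to the more substituted terminus C7, giving the exocyclic methylene lactone with H‑7 cis to H‑6.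

Step 13
Reactants: 11 trans-4-(TBS-oxy)-3-R-1-(TES-oxy)cyclopent-1-ene
Product: 22 2-hydroxy-3-R-4-(TBS-oxy)cyclopentan-1-one (all-trans), via silyloxy epoxide 21 (not isolated)
Conditions: DMDO (1.05 equiv), acetone/CH2Cl2, −78 °C; then 10% aq. citric acid, THF, 0 °C
Reagents that add atoms: dimethyldioxirane (CC1(C)OO1)
Why: Rubottom oxidation: the electron-rich silyl enol ether should be epoxidised in preference to the 1,1-disubstituted alkene and the electron-poor butenolide, anti to the neighbouring side chain, and mild acid releases the α-hydroxy ketone.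

Step 14
Reactants: 22 2-hydroxy-3-R-4-(TBS-oxy)cyclopentan-1-one
Product: 24 2-hydroxy-3-R-4-(TBS-oxy)cyclopent-2-en-1-one, via cyclopentanedione 23 (not isolated)
Conditions: Dess–Martin periodinane, CH2Cl2, 0 °C to rt
Reagents that add atoms: none
Why: Dess–Martin oxidation gives the cyclopentane-1,2-dione 23, which tautomerises to the conjugated diosphenol (enol towards C1′), so the C1′ and C2′ stereocentres disappear.

Step 15
Reactants: 24 2-hydroxy-3-R-4-(TBS-oxy)cyclopent-2-en-1-one
Product: 25 2,4-bis(TBS-oxy)-3-R-cyclopent-2-en-1-one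
Conditions: TBSCl, imidazole, DMF, 0 °C
Reagents that add atoms: tert-butyl(chloro)dimethylsilane (CC(C)(C)[Si](C)(C)Cl)
Why: O-Silylation of the acidic enol fixes the 1-siloxy diene C2′=C1′–C10′=C14′.

Step 16
Reactants: 20 7-epi-dehydrozaluzanin C; 25 2,4-bis(TBS-oxy)-3-R-cyclopent-2-en-1-one
Product: 26 5′,6′-seco spiro adduct (cyclohexene C2′–C1′=C10′–C14′–C15–C4; 2′α-OTBS, 5′α-OTBS, 3′-ketone, butenolide on C8′)
Conditions: Me2AlCl (0.2 equiv), CH2Cl2, −78 to −30 °C
Reagents that add atoms: none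
Why: Lewis-acid-catalysed Diels–Alder reaction of a 1-siloxy diene with an exocyclic enone: the donor oxygen on C2′ directs C14′ to C15 and C2′ to C4 ("ortho" adduct), the diene should add to the convex α face of 20 with the C3 carbonyl endo, which sets C4 and C2′, and 25 is approached anti to its 5′-silyloxy group, a centre that is removed in step 17.

Step 17
Reactants: 26 5′,6′-seco spiro adduct
Product: 27 5′,6′-seco dienone (C3′ ketone, C4′=C5′, C1′=C10′; 2′α-OTBS)
Conditions: AcOH/H2O 9:1, 50 °C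
Reagents that add atoms: none
Why: Acid-promoted β-elimination of the allylic 5′-silyloxy group (as in step 6) gives the cross-conjugated dienone, while the hindered tertiary 2′-silyl ether and the primary TBDPS ether should survive.

Step 18
Reactants: 27 5′,6′-seco dienone
Product: 28 15′-hydroxy derivative of 27 (hydroxymethyl on C4′)
Conditions: 37% aq. CH2O (3 equiv), DMAP (0.3 equiv), THF/H2O 1:1, rt
Reagents that add atoms: formaldehyde (C=O)
Why: Morita–Baylis–Hillman hydroxymethylation at C4′; only this half has an enone with an α-hydrogen, so C15′ is introduced without touching the C3 ketone of the other half.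

Step 19
Reactants: 28 15′-hydroxy derivative of 27
Product: 29 15′-acetoxy derivative of 27
Conditions: Ac2O, pyridine, DMAP (cat.), CH2Cl2, 0 °C
Reagents that add atoms: acetic anhydride (CC(=O)OC(C)=O)
Why: Acetylation gives the allylic acetate for the key step.

Step 20
Reactants: 29 15′-acetoxy derivative of 27
Product: 31 hexacyclic butenolide (2′α-OTBS, 13′-OTBDPS, C4′=C15′, C7′=C11′; 5′α-H, 6′β-H), via caesium enolate 30 (not isolated)
Conditions: Cs2CO3 (1.5 equiv), MeCN (0.002 M), −10 °C to rt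
Reagents that add atoms: none
Why: Cs2CO3 deprotonates the butenolide at C6′ to the furanone dienolate, which adds through C6′ to C5′, the β-carbon of the C3′ enone, and the resulting enolate 30 expels acetate from C15′ (E1cB), so one operation closes the seven-membered ring, creates C5′ and C6′ and releases the C4′=C15′ methylene. The closest known reaction type is the γ-selective vinylogous Michael addition/allylic alkylation of butenolides with Morita–Baylis–Hillman acetates and carbonates, run here intramolecularly as in step 9. The ring closes in the 7-(enolendo)-exo-trig mode. C5′ should be attacked on its β face, because the bulky 2′-OTBS group stands axially over the α face next to C1′ whereas C4 on the β face is tied back into the cyclohexene with its substituents pointing away from C5′; C6′ should follow from the same open antiperiplanar transition state as in step 9, with the small C6′–H between C1′ and C4′, giving H‑6′ anti to H‑5′. The step needs 1,4-addition at C5′ rather than 1,6-addition at C10′, γ- rather than α-attack of the dienolate, and cyclisation rather than oligomerisation: C10′ is fully substituted and its attack would be a disfavoured 5-(enolendo) closure, the α-carbon C11′ would have to become quaternary, and high dilution favours the intramolecular path.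

Step 21
Reactants: 31 hexacyclic butenolide
Product: 32 2′,13′-diol
Conditions: 48% aq. HF, MeCN, 0 °C to rt
Reagents that add atoms: none
Why: Acidic fluoride cleaves the primary TBDPS ether and the tertiary TBS ether and avoids the retro-aldol cleavage of the C2′–C4 bond that a basic fluoride source could cause.

Step 22
Reactants: 32 2′,13′-diol
Product: 33 13′-methyl carbonate
Conditions: ClCO2Me, pyridine, CH2Cl2, 0 °C
Reagents that add atoms: methyl chloroformate (COC(=O)Cl)
Why: Selective carbonate formation at the primary allylic alcohol; the tertiary α-ketol should not react.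

Step 23
Reactants: 33 13′-methyl carbonate
Product: 34 target CNP0269880.1
Conditions: Pd2(dba)3·CHCl3 (2.5 mol%), PBu3 (10 mol%), HCO2H, Et3N, THF, rt
Reagents that add atoms: none
Why: Palladium-catalysed formate reduction with allylic transposition as in step 12: hydride should go to C7′ from the convex face syn to H‑6′, giving the second cis-fused α-methylene lactone and the target.

## Compound list

1 | but-2-yne-1,4-diol | OCC#CCO | starting material
2 | (4-bromobut-1-yn-1-yl)trimethylsilane | C[Si](C)(C)C#CCCBr | starting material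
3 | [4-(trimethylsilyl)but-3-yn-1-yl]magnesium bromide | C[Si](C)(C)C#CCC[Mg]Br | intermediate
4 | alkenylmagnesium chelate from anti-carbomagnesiation of 1 (Mg and new alkyl group trans), as tris(bromomagnesium) species | Br[Mg]OC/C(CCC#C[Si](C)(C)C)=C(/CO[Mg]Br)[Mg]Br | intermediate
5 | 3-(hydroxymethyl)-4-[4-(trimethylsilyl)but-3-yn-1-yl]furan-2(5H)-one | OCC1=C(CCC#C[Si](C)(C)C)COC1=O | intermediate
6 | 4-(but-3-yn-1-yl)-3-(hydroxymethyl)furan-2(5H)-one | OCC1=C(CCC#C)COC1=O | intermediate
7 | 4-(but-3-yn-1-yl)-3-{[(tert-butyldiphenylsilyl)oxy]methyl}furan-2(5H)-one | C#CCCC1=C(CO[Si](c2ccccc2)(c2ccccc2)C(C)(C)C)C(=O)OC1 | intermediate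
8 | (Z)-2-bromo-1-(9-borabicyclo[3.3.1]nonan-9-yl)alkene from syn-bromoboration of 7 | Br/C(CCC1=C(CO[Si](c2ccccc2)(c2ccccc2)C(C)(C)C)C(=O)OC1)=C\B1C2CCCC1CCC2 | intermediate
9 | 4-(3-bromobut-3-en-1-yl)-3-{[(tert-butyldiphenylsilyl)oxy]methyl}furan-2(5H)-one | C=C(Br)CCC1=C(CO[Si](c2ccccc2)(c2ccccc2)C(C)(C)C)C(=O)OC1 | intermediate
10 | (R)-4-[(tert-butyldimethylsilyl)oxy]cyclopent-2-en-1-one | O=C1C=C[C@H](O[Si](C)(C)C(C)(C)C)C1 | starting material
11 | trans-4-(TBS-oxy)-3-R-1-(TES-oxy)cyclopent-1-ene | CC[Si](CC)(CC)OC1=C[C@@H](C(=C)CCC2=C(CO[Si](c3ccccc3)(c3ccccc3)C(C)(C)C)C(=O)OC2)[C@H](O[Si](C)(C)C(C)(C)C)C1 | intermediate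
12 | trans-4-(TBS-oxy)-3-R-cyclopentan-1-one | O=C1C[C@@H](C(=C)CCC2=C(CO[Si](c3ccccc3)(c3ccccc3)C(C)(C)C)C(=O)OC2)[C@H](O[Si](C)(C)C(C)(C)C)C1 | intermediate
13 | (R)-4-R-cyclopent-2-en-1-one | O=C1C[C@@H](C(=C)CCC2=C(CO[Si](c3ccccc3)(c3ccccc3)C(C)(C)C)C(=O)OC2)C=C1 | intermediate
14 | 2-(hydroxymethyl)-4-R-cyclopent-2-en-1-one | O=C1C[C@@H](C(=C)CCC2=C(CO[Si](c3ccccc3)(c3ccccc3)C(C)(C)C)C(=O)OC2)C=C1CO | intermediate
15 | (5-oxo-3-R-cyclopent-1-en-1-yl)methyl acetate | O=C1C[C@@H](C(=C)CCC2=C(CO[Si](c3ccccc3)(c3ccccc3)C(C)(C)C)C(=O)OC2)C=C1COC(C)=O | intermediate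
16 | caesium C3 enolate of the cyclised adduct, C15 acetoxy group still in place | CC(=O)OCC1=C([O-])C[C@H]2C(=C)CCC3=C(CO[Si](c4ccccc4)(c4ccccc4)C(C)(C)C)C(=O)O[C@@H]3[C@H]21.[Cs+] | intermediate
17 | 13-(TBDPS-oxy)-3-oxoguaia-4(15),7(11),10(14)-trien-12,6-olide (1α-H, 5α-H, 6β-H) | C=C1C(=O)C[C@H]2C(=C)CCC3=C(CO[Si](c4ccccc4)(c4ccccc4)C(C)(C)C)C(=O)O[C@@H]3[C@H]21 | intermediate
18 | 13-hydroxy-3-oxoguaia-4(15),7(11),10(14)-trien-12,6-olide | C=C1C(=O)C[C@H]2C(=C)CCC3=C(CO)C(=O)O[C@@H]3[C@H]21 | intermediate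
19 | 13-[(methoxycarbonyl)oxy]-3-oxoguaia-4(15),7(11),10(14)-trien-12,6-olide | C=C1C(=O)C[C@H]2C(=C)CCC3=C(COC(=O)OC)C(=O)O[C@@H]3[C@H]21 | intermediate
20 | 7-epi-dehydrozaluzanin C (1α-H, 5α-H, 6β-H, 7β-H; cis-fused lactone) | C=C1C(=O)C[C@H]2C(=C)CC[C@@H]3C(=C)C(=O)O[C@@H]3[C@H]21 | intermediate
21 | 1,2-epoxide of 11 (epoxide anti to R; 1-OTES) | CC[Si](CC)(CC)O[C@@]12O[C@@H]1[C@@H](C(=C)CCC3=C(CO[Si](c4ccccc4)(c4ccccc4)C(C)(C)C)C(=O)OC3)[C@H](O[Si](C)(C)C(C)(C)C)C2 | intermediate
22 | 2-hydroxy-3-R-4-(TBS-oxy)cyclopentan-1-one (all-trans) | O=C1[C@H](O)[C@@H](C(=C)CCC2=C(CO[Si](c3ccccc3)(c3ccccc3)C(C)(C)C)C(=O)OC2)[C@H](O[Si](C)(C)C(C)(C)C)C1 | intermediate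
23 | trans-3-R-4-(TBS-oxy)cyclopentane-1,2-dione | O=C1C(=O)[C@@H](C(=C)CCC2=C(CO[Si](c3ccccc3)(c3ccccc3)C(C)(C)C)C(=O)OC2)[C@H](O[Si](C)(C)C(C)(C)C)C1 | intermediate
24 | 2-hydroxy-3-R-4-(TBS-oxy)cyclopent-2-en-1-one | O=C1C(O)=C(C(=C)CCC2=C(CO[Si](c3ccccc3)(c3ccccc3)C(C)(C)C)C(=O)OC2)[C@H](O[Si](C)(C)C(C)(C)C)C1 | intermediate
25 | 2,4-bis(TBS-oxy)-3-R-cyclopent-2-en-1-one | O=C1C(O[Si](C)(C)C(C)(C)C)=C(C(=C)CCC2=C(CO[Si](c3ccccc3)(c3ccccc3)C(C)(C)C)C(=O)OC2)[C@H](O[Si](C)(C)C(C)(C)C)C1 | intermediate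
26 | 5′,6′-seco spiro Diels–Alder adduct (2′α-OTBS, 5′α-OTBS, 3′-ketone, 13′-OTBDPS butenolide on C8′) | O=C1C[C@@H](O[Si](C)(C)C(C)(C)C)C2=C(CCC3=C(CO[Si](c4ccccc4)(c4ccccc4)C(C)(C)C)C(=O)OC3)CC[C@]3(C(=O)C[C@H]4C(=C)CC[C@@H]5C(=C)C(=O)O[C@@H]5[C@H]43)[C@]12O[Si](C)(C)C(C)(C)C | intermediate
27 | 5′,6′-seco dienone (C4′=C5′, C1′=C10′, 2′α-OTBS) | O=C1C=CC2=C(CCC3=C(CO[Si](c4ccccc4)(c4ccccc4)C(C)(C)C)C(=O)OC3)CC[C@]3(C(=O)C[C@H]4C(=C)CC[C@@H]5C(=C)C(=O)O[C@@H]5[C@H]43)[C@]12O[Si](C)(C)C(C)(C)C | intermediate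
28 | 15′-hydroxy derivative of 27 (CH2OH on C4′) | O=C1C(CO)=CC2=C(CCC3=C(CO[Si](c4ccccc4)(c4ccccc4)C(C)(C)C)C(=O)OC3)CC[C@]3(C(=O)C[C@H]4C(=C)CC[C@@H]5C(=C)C(=O)O[C@@H]5[C@H]43)[C@]12O[Si](C)(C)C(C)(C)C | intermediate
29 | 15′-acetoxy derivative of 27 | O=C1C(COC(C)=O)=CC2=C(CCC3=C(CO[Si](c4ccccc4)(c4ccccc4)C(C)(C)C)C(=O)OC3)CC[C@]3(C(=O)C[C@H]4C(=C)CC[C@@H]5C(=C)C(=O)O[C@@H]5[C@H]43)[C@]12O[Si](C)(C)C(C)(C)C | intermediate
30 | caesium C3′ enolate of the cyclised adduct, C15′ acetoxy group still in place | CC(=O)OCC1=C([O-])[C@]2(O[Si](C)(C)C(C)(C)C)C3=C(CCC4=C(CO[Si](c5ccccc5)(c5ccccc5)C(C)(C)C)C(=O)O[C@@H]4[C@@H]13)CC[C@]21C(=O)C[C@H]2C(=C)CC[C@@H]3C(=C)C(=O)O[C@@H]3[C@H]21.[Cs+] | intermediate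
31 | hexacyclic butenolide (2′α-OTBS, 13′-OTBDPS, C4′=C15′, C7′=C11′) | C=C1C(=O)[C@]2(O[Si](C)(C)C(C)(C)C)C3=C(CCC4=C(CO[Si](c5ccccc5)(c5ccccc5)C(C)(C)C)C(=O)O[C@@H]4[C@@H]13)CC[C@]21C(=O)C[C@H]2C(=C)CC[C@@H]3C(=C)C(=O)O[C@@H]3[C@H]21 | intermediate
32 | 2′,13′-diol | C=C1C(=O)[C@]2(O)C3=C(CCC4=C(CO)C(=O)O[C@@H]4[C@@H]13)CC[C@]21C(=O)C[C@H]2C(=C)CC[C@@H]3C(=C)C(=O)O[C@@H]3[C@H]21 | intermediate
33 | 13′-methyl carbonate of 32 | C=C1C(=O)[C@]2(O)C3=C(CCC4=C(COC(=O)OC)C(=O)O[C@@H]4[C@@H]13)CC[C@]21C(=O)C[C@H]2C(=C)CC[C@@H]3C(=C)C(=O)O[C@@H]3[C@H]21 | intermediate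
34 | CNP0269880.1 | C=C1C(=O)[C@]2(O)C3=C(CC[C@@H]4C(=C)C(=O)O[C@@H]4[C@@H]13)CC[C@]21C(=O)C[C@H]2C(=C)CC[C@@H]3C(=C)C(=O)O[C@@H]3[C@H]21 | target

## Summary and risks

Total step count: 23. Longest linear sequence: 20 steps (steps 1–12, then 16–23); steps 13–15 form the branch from 11 to diene 25.

Steps most likely to fail:

Step 20 (key step). The dienolate may add to the wrong face of C5′, add 1,6 at C10′, or the product may epimerise at C6′ under the basic conditions. Fallback: the same bond would be made through a π-allylpalladium electrophile. Alcohol 28 is converted (Boc2O, DMAP, CH2Cl2) into the tert-butyl carbonate F1. Pd2(dba)3·CHCl3 with 1,2-bis(diphenylphosphino)ethane in toluene ionises F1 with loss of CO2, the tert-butoxide set free deprotonates the butenolide, and the dienolate attacks the C5′ terminus of the 2-acyl-π-allyl complex (Tsuji–Trost cyclisation; seven- rather than nine-membered ring), which returns to 31. Because palladium sits on the less hindered face and the nucleophile enters opposite to it, this path is stereocomplementary to the direct addition.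

Step 16. The (Z)-configured 1-siloxy diene may be too unreactive, may be desilylated by the Lewis acid, or may lose endo selectivity. Fallback: the free diosphenol 24 and enone 20 are joined by a base-mediated Michael–aldol annulation (K2CO3, MeCN). The diosphenolate adds through C14′ to C15, and the resulting C3 enolate adds through C4 to the C2′ carbonyl of the 1,2-dione, giving the tertiary alcohol F2. Silylation (TBSOTf, 2,6-lutidine, CH2Cl2, −78 °C) returns to 26.

Step 23. Hydride transfer may go to C13′ instead of C7′ or to the wrong face, and the palladium hydride may reduce the two exocyclic enone systems. Fallback: starting from diol 32, Mitsunobu displacement of the primary allylic alcohol with 2-nitrobenzenesulfonylhydrazide (PPh3, DEAD, THF, −30 °C) gives the sulfonylhydrazine F3. On warming this loses 2-nitrobenzenesulfinic acid to the monoalkyl diazene F4, and sigmatropic loss of N2 transfers hydrogen to C7′ with allylic transposition, which arrives at 34 directly without metal or hydride.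

Further compounds
F1 | step 20 | 15′-(tert-butoxycarbonyloxy) derivative of 27 (tert-butyl carbonate of 28) | O=C1C(COC(=O)OC(C)(C)C)=CC2=C(CCC3=C(CO[Si](c4ccccc4)(c4ccccc4)C(C)(C)C)C(=O)OC3)CC[C@]3(C(=O)C[C@H]4C(=C)CC[C@@H]5C(=C)C(=O)O[C@@H]5[C@H]43)[C@]12O[Si](C)(C)C(C)(C)C
F2 | step 16 | 2′-hydroxy analogue of 26 (free tertiary alcohol) | O=C1C[C@@H](O[Si](C)(C)C(C)(C)C)C2=C(CCC3=C(CO[Si](c4ccccc4)(c4ccccc4)C(C)(C)C)C(=O)OC3)CC[C@]3(C(=O)C[C@H]4C(=C)CC[C@@H]5C(=C)C(=O)O[C@@H]5[C@H]43)[C@]12O
F3 | step 23 | 13′-[1-(2-nitrobenzenesulfonyl)hydrazin-1-yl] derivative from 32 | C=C1C(=O)[C@]2(O)C3=C(CCC4=C(CN(N)S(=O)(=O)c5ccccc5[N+](=O)[O-])C(=O)O[C@@H]4[C@@H]13)CC[C@]21C(=O)C[C@H]2C(=C)CC[C@@H]3C(=C)C(=O)O[C@@H]3[C@H]21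
F4 | step 23 | 13′-diazenyl derivative (monoalkyl diazene) | C=C1C(=O)[C@]2(O)C3=C(CCC4=C(CN=N)C(=O)O[C@@H]4[C@@H]13)CC[C@]21C(=O)C[C@H]2C(=C)CC[C@@H]3C(=C)C(=O)O[C@@H]3[C@H]21
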